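**Retrosynthetic overview**
1. The 5-OH comes last, by chelation-controlled 5-O-demethylation of hexamethoxyflavone 9.
2. Key disconnection C2–C1': C2 of chromone 6 is used as a carbanion (2-chromenylzinc 8, an α-oxyvinyl/masked aroyl anion and β-acylvinyl anion) and joined to unprotected aryl bromide 7; both carbons are electrophilic in their native form.
3. Chromone 6 (ring C) comes from 2-hydroxyaryl methoxymethyl ketone 4 plus one carbon from DMF-DMA; the 3-OMe is already in place.
4. Ketone 4 comes from pentamethoxybenzene 1 and methoxyacetyl chloride 2 (Friedel–Crafts acylation with ortho-demethylation).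
5. Ring order: A bought intact, C closed in step 2, B (bought intact) attached in step 3.

Assumption: the target is achiral (no stereocentre, no stable axis), so no stereocontrol is needed; the only stereo element on the way is the C=C geometry of transient enaminone 5, which is lost on cyclisation.

**Step 1**
Reactants: 1 pentamethoxybenzene; 2 methoxyacetyl chloride
Product: 4 1-(2-hydroxy-3,4,5,6-tetramethoxyphenyl)-2-methoxyethan-1-one, via pentamethoxyphenyl methoxymethyl ketone 3 (not isolated)
Conditions: AlCl3 (2.5 equiv), CH2Cl2, 0 °C → rt; aq. HCl work-up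
Reagents that add atoms: none
Why: Friedel–Crafts acylation occurs at the only free position of the electron-rich arene, and AlCl3 held in a six-membered chelate between the new C=O and an ortho-OMe then cleaves that methyl ether (the two ortho-OMe groups are equivalent by symmetry), a chelation-assisted ortho-demethylation.

**Step 2**
Reactants: 4 1-(2-hydroxy-3,4,5,6-tetramethoxyphenyl)-2-methoxyethan-1-one
Product: 6 3,5,6,7,8-pentamethoxy-4H-chromen-4-one, via enaminone 5 (not isolated)
Conditions: DMF-DMA (3 equiv), toluene, 100 °C; evaporate; then conc. HCl, CH2Cl2, 40 °C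
Reagents that add atoms: N,N-dimethylformamide dimethyl acetal, COC(OC)N(C)C
Why: the activated α-methylene condenses with the amide acetal to the enaminone, and acid-promoted 6-endo addition–elimination of the phenol OH at the enamine carbon expels dimethylamine and closes the pyranone (enaminone chromone synthesis).

**Step 3**
Reactants: 6 3,5,6,7,8-pentamethoxy-4H-chromen-4-one; 7 4-bromo-3-methoxyphenol
Product: 9 2-(4-hydroxy-2-methoxyphenyl)-3,5,6,7,8-pentamethoxy-4H-chromen-4-one, via chromen-2-ylzinc chloride 8 (not isolated)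
Conditions: 6 (1.25 equiv), TMPZnCl·LiCl (1.5 equiv), THF, 25 °C, 1 h; then added over 1 h to 7 (1.0 equiv), Pd(OAc)2 (2 mol %), SPhos (4 mol %), THF, 25 → 50 °C; aq. NH4Cl
Reagents that add atoms: none
Why: TMPZnCl·LiCl removes the only ring C–H of 6 (C2–H, acidified by O1 and the 3-OMe, C3 being blocked) without attacking C4=O, so the normally electrophilic β-carbon of the vinylogous ester becomes an α-oxyvinylzinc nucleophile (masked aroyl anion / β-acylvinyl anion, a reversed-polarity d-synthon) that is joined to the electrophilic C–Br carbon of 7 by Pd/SPhos Negishi cross-coupling, organozincs being slow enough as bases to tolerate the free ArOH on slow addition (deprotonative zincation / Negishi coupling).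

**Step 4**
Reactants: 9 2-(4-hydroxy-2-methoxyphenyl)-3,5,6,7,8-pentamethoxy-4H-chromen-4-one
Product: 10 5,4'-dihydroxy-3,6,7,8,2'-pentamethoxyflavone
Conditions: BCl3 (1 M in CH2Cl2, 2.5 equiv), CH2Cl2, −78 → 0 °C, 1 h; then MeOH, aq. NaHCO3
Reagents that add atoms: none
Why: BCl3 binds C4=O and the peri 5-OMe oxygen in a six-membered boron chelate and cleaves only that methyl ether at low temperature, leaving the 3-, 6-, 7-, 8- and 2'-OMe groups intact (chelation-controlled selective 5-O-demethylation; one extra equivalent is taken up reversibly by the 4'-OH).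

**Compound list**
1 | pentamethoxybenzene | COc1cc(OC)c(OC)c(OC)c1OC | starting material
2 | methoxyacetyl chloride | COCC(=O)Cl | starting material
3 | 2-methoxy-1-(pentamethoxyphenyl)ethan-1-one | COCC(=O)c1c(OC)c(OC)c(OC)c(OC)c1OC | intermediate (not isolated)
4 | 1-(2-hydroxy-3,4,5,6-tetramethoxyphenyl)-2-methoxyethan-1-one | COCC(=O)c1c(O)c(OC)c(OC)c(OC)c1OC | intermediate
5 | (Z)-3-(dimethylamino)-1-(2-hydroxy-3,4,5,6-tetramethoxyphenyl)-2-methoxyprop-2-en-1-one | CN(C)/C=C(\OC)C(=O)c1c(O)c(OC)c(OC)c(OC)c1OC | intermediate (not isolated)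
6 | 3,5,6,7,8-pentamethoxy-4H-chromen-4-one | COc1coc2c(OC)c(OC)c(OC)c(OC)c2c1=O | intermediate
7 | 4-bromo-3-methoxyphenol | COc1cc(O)ccc1Br | starting material
8 | (3,5,6,7,8-pentamethoxy-4-oxo-4H-chromen-2-yl)zinc chloride | COc1c([Zn]Cl)oc2c(OC)c(OC)c(OC)c(OC)c2c1=O | intermediate (not isolated)
9 | 2-(4-hydroxy-2-methoxyphenyl)-3,5,6,7,8-pentamethoxy-4H-chromen-4-one | COc1cc(O)ccc1-c1oc2c(OC)c(OC)c(OC)c(OC)c2c(=O)c1OC | intermediate
10 | 5,4'-dihydroxy-3,6,7,8,2'-pentamethoxyflavone | COc1cc(O)ccc1-c1oc2c(OC)c(OC)c(OC)c(O)c2c(=O)c1OC | target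

**Totals**
Total step count: 4. Longest linear sequence: 4 (steps 1 → 2 → 3 → 4; compounds 2 and 7 are bought).

**Steps most likely to fail, with fallbacks**

Step 3 (key coupling) is the riskiest: the free phenol of 7 may protonate zinc reagent 8, and the electron-rich bromide adds slowly to Pd. The fallback sets out from 7 and keeps the same C2-carbanion coupling but removes the acidic proton. Compound 7 is silylated (TBSCl, imidazole, DMF, rt) to (4-bromo-3-methoxyphenoxy)(tert-butyl)dimethylsilane F1. F1 is coupled with 8 (Pd(OAc)2/SPhos, THF, 50 °C, no slow addition needed) to 2-[4-(tert-butyldimethylsilyloxy)-2-methoxyphenyl]-3,5,6,7,8-pentamethoxy-4H-chromen-4-one F2. The silyl ether is cleaved with TBAF (THF, 0 °C), and the route is rejoined at 9.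

Step 1 is next: the methoxyacetyl cation may lose CO under AlCl3, or more than one methyl ether may be cleaved. The fallback sets out from 1 and separates C–C bond formation from demethylation. Compound 1 is lithiated at its only C–H (n-BuLi, TMEDA, THF, 0 °C) to pentamethoxyphenyllithium F3. F3 is acylated with N,2-dimethoxy-N-methylacetamide (COCC(=O)N(C)OC, −78 → 0 °C) to give 3, now isolated. One ortho-OMe of 3 is then cleaved with BCl3 (1.1 equiv, CH2Cl2, −78 → 0 °C), and the route is rejoined at 4.

Step 4 is third: BCl3 may also cleave the 6-OMe next to the new 5-OH, or the 3-OMe. The fallback sets out from 6 and moves the demethylation to the simpler chromone, with a hydrogenolysable group on O5.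
- Compound 6 is treated with BCl3 (1.2 equiv, CH2Cl2, −78 → 0 °C) to give 5-hydroxy-3,6,7,8-tetramethoxy-4H-chromen-4-one F4.
- F4 is benzylated (BnBr, K2CO3, DMF, 60 °C) to 5-(benzyloxy)-3,6,7,8-tetramethoxy-4H-chromen-4-one F5.
- F5 is zincated with TMPZnCl·LiCl (THF, 25 °C) to [5-(benzyloxy)-3,6,7,8-tetramethoxy-4-oxo-4H-chromen-2-yl]zinc chloride F6.
- F6 is coupled with 7 as in step 3 to 5-(benzyloxy)-2-(4-hydroxy-2-methoxyphenyl)-3,6,7,8-tetramethoxy-4H-chromen-4-one F7.
- Hydrogenolysis of F7 (H2 1 atm, 10 % Pd/C, EtOAc/MeOH, rt) rejoins the route at 10.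

**Further compounds**
F1 | step 3 | (4-bromo-3-methoxyphenoxy)(tert-butyl)dimethylsilane | COc1cc(O[Si](C)(C)C(C)(C)C)ccc1Br
F2 | step 3 | 2-[4-(tert-butyldimethylsilyloxy)-2-methoxyphenyl]-3,5,6,7,8-pentamethoxy-4H-chromen-4-one | COc1cc(O[Si](C)(C)C(C)(C)C)ccc1-c1oc2c(OC)c(OC)c(OC)c(OC)c2c(=O)c1OC
F3 | step 1 | pentamethoxyphenyllithium | [Li]c1c(OC)c(OC)c(OC)c(OC)c1OC
F4 | step 4 | 5-hydroxy-3,6,7,8-tetramethoxy-4H-chromen-4-one | COc1coc2c(OC)c(OC)c(OC)c(O)c2c1=O
F5 | step 4 | 5-(benzyloxy)-3,6,7,8-tetramethoxy-4H-chromen-4-one | COc1coc2c(OC)c(OC)c(OC)c(OCc3ccccc3)c2c1=O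
F6 | step 4 | [5-(benzyloxy)-3,6,7,8-tetramethoxy-4-oxo-4H-chromen-2-yl]zinc chloride | COc1c([Zn]Cl)oc2c(OC)c(OC)c(OC)c(OCc3ccccc3)c2c1=O
F7 | step 4 | 5-(benzyloxy)-2-(4-hydroxy-2-methoxyphenyl)-3,6,7,8-tetramethoxy-4H-chromen-4-one | COc1cc(O)ccc1-c1oc2c(OC)c(OC)c(OC)c(OCc3ccccc3)c2c(=O)c1OC
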